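(The numbers in the tables come from a simulation with made-up constants; the scatter is artificial.)

Follow the substrate.

| flask | substrate | remark | time |
|---|---|---|---|
| Monday's | 0.018 M | run made earlier |  |
| Saturday's | 0.058 M | run made earlier |  |
| Friday's | 0.24 M | run made earlier |  |
| south | 0.015 M |  | 1.0 h |
| north-east | 0.080 M |  | 1.0 h |
| east | 0.030 M |  | 1.0 h |
| south-east | 0.20 M |  | 1.0 h |
| north | 0.15 M |  | 1.0 h |
| west | 0.050 M |  | 1.0 h |

| run | time / min | target / % | substrate / % |
|---|---|---|---|
| Monday's | 3.00 | 0.4 | 85.6 |
| Monday's | 6.00 | 0 | 71.7 |
| Monday's | 12.0 | 1.9 | 51.7 |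
| Monday's | 20.0 | 3.6 | 35.4 |
| Monday's | 40.0 | 18.3 | 14.7 |
| Saturday's | 8.00 | 0.7 | 57.5 |
| Saturday's | 15.0 | 2.4 | 37.4 |
| Saturday's | 25.0 | 7.3 | 21.9 |
| Saturday's | 30.0 | 9.3 | 17.1 |
| Saturday's | 40.0 | 16.1 | 11.5 |
| Friday's | 4.00 | 0.3 | 57.9 |
| Friday's | 10.0 | 1.3 | 30.0 |
| Friday's | 20.0 | 3.1 | 15.3 |
| Friday's | 30.0 | 6.5 | 8.9 |
| Friday's | 40.0 | 12.2 | 6.1 |

(readings scatter by 0.5 percentage points)

1. ranking by amount of target, in percent of the substrate charged, from high to low, at 1.0 h (south / north-east / east / south-east / north / west)
2. the amount of target, in percent of the substrate charged of the flask you put first, at 1.0 h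
3. the amount of target, in percent of the substrate charged of the flask you put last, at 1.0 h



Two chemists argue over these flasks. The first holds that every step is first-order, so percentages run alike whatever the charge, and she points to target at the last reading: 18.3 % in Monday's run, 16.1 % in Saturday's. Carrying Saturday's last rise on to the asked time, she expects about 29.7 % in every flask.

The second writes the balance of the substrate. Its apparent first-order constant, ln(charged/left)/time, reads 0.0550 min⁻¹ in Monday's run and 0.137 min⁻¹ early in Friday's, higher at the larger charge. Against the mean concentrations of those intervals, 0.0132 M and 0.185 M, the loss reads a·S + b·S squared, where S is the substrate concentration, with b = 0.475 M⁻¹ min⁻¹ and a = 0.0487 min⁻¹.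

Integrating gives the quantity I carry. The first-order share of south, 0.933, is the fraction of the charged substrate that leaves by the a·S term, a selectivity equal to ln(1 + x)/x with x = b·charge/a. For south-east it is 0.555, lower.

I side with the second. I take target to come from the part that leaves by the a·S term; her share falls as the charge rises, so on that reckoning south comes first and south-east last. Dividing the first chemist's figure by Saturday's share, 0.792, and multiplying by each flask's share, I get 35.0 % for south and 20.8 % for south-east.

The forecast has the same order but higher numbers, south > east > west > north-east > north > south-east with 37 % and 26 %, holding that “target forms only through the first-order branch”.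

The simulation gives south > east > west > north-east > north > south-east, with 36.0 % and 22.7 %, a spread of 13 percentage points, and my figures lie 1 point and 1.9 points below. The first chemist's view has its region around south: with the time held, south's target stays within 5 points of itself down to at least 0.00187 M and up to 0.0606 M.

    substrate ⇌ intermediate A (K = 16.0, k = 8.20 × 10⁻⁴ s⁻¹)
    intermediate A → intermediate B (k = 4.40 × 10⁻⁴ s⁻¹)
    intermediate B ⇌ target (K = 18.0, k = 7.70 × 10⁻⁴ s⁻¹)
    substrate + intermediate B → side product (k = 9.00 × 10⁻⁴ M⁻¹ s⁻¹)
    2 substrate → self-condensation product (k = 0.00420 M⁻¹ s⁻¹)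

The substrate's half-life by the forward step to intermediate A alone is 0.235 h in south and south-east, while by self-condensation alone its first half-life is 2.20 h in south, ten times as long. In south-east that first half-life is 0.165 h, shorter than the forward step's, and after 1.00 h self-condensation product stands at 46.3 % there against 7.20 % in south.

Left until 4.0 h, south should hold about 93.3 % of its charge in target and the intermediates together. The simulation gives 86.6 % target, 5.32 % intermediate B and 0.489 % intermediate A, together 92.4 %, beside 7.25 % self-condensation product and 0.0586 % substrate.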